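**Strategy.** The target is a cis-fused (5β-H) drimane ether of isofraxidin. In ring B, C9 sits between the quaternary C10 and C8, whose exocyclic methylene is a masked ketone; C9 and C10 are therefore the α- and β-carbons of a ring B enone. Both the C9–C11 and the C10–CH3 bonds are made in one operation: lithium dimethylcuprate adds to an enantioenriched Δ9(10)-octalin-8-one, and the regiodefined enolate is alkylated at C9 by 7-(chloromethoxy)-6,8-dimethoxycoumarin. Three components are joined, and the quaternary centre, the cis ring fusion and C9 are set together. The enone comes from Birch reduction of a tetralone ketal and asymmetric isomerisation; methylenation, deketalisation and C2 acetoxylation follow.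

Key step: step 6

Remarks and assumptions
- Drimane numbering is used for the decalin: ring A = C1, C2, C3, C4, C5, C10; ring B = C5, C6, C7, C8, C9, C10; C11 = OCH2; C12 = exocyclic CH2. β is the face that carries the C10 methyl.
- The target SMILES places H-5 on the same face as the C10 methyl, so the decalin is cis-fused (10β-CH3, 5β-H, 9β-CH2OAr, 2α-OAc; 2R,5S,9S,10S). The route is planned for this.
- The sense of induction of the amine catalyst in step 4 is not predicted here; the pseudo-enantiomer (quinine or quinidine series) that gives the 5S enone is to be chosen after a test run.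
- 6-Methoxy-2-tetralone, isofraxidin and chloromethyl chlorosulfate are taken as commercial.

Step 1
Reactants: 1 6-methoxy-2-tetralone
Product: 3 6-methoxy-1,1-dimethyl-2-tetralone, via monomethyl tetralone 2 (not isolated)
Conditions: NaH (2.5 equiv), MeI (3 equiv), THF, 0 °C to rt
Reagents that add atoms: iodomethane, CI
Why: Double enolate C-alkylation, in which C1 is benzylic and α to the ketone, so both deprotonations and both methylations take place there and no stereocentre results.

Step 2
Reactants: 3 6-methoxy-1,1-dimethyl-2-tetralone
Product: 4 6-methoxy-1,1-dimethyl-2-tetralone ethylene ketal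
Conditions: HOCH2CH2OH, TsOH·H2O (cat.), toluene, reflux, Dean–Stark
Reagents that add atoms: ethylene glycol, OCCO
Why: Acid-catalysed ketalisation with azeotropic removal of water masks the ketone, which lithium in ammonia would otherwise reduce, as a dioxolane that is inert in the Birch, cuprate and enolate steps.

Step 3
Reactants: 4 6-methoxy-1,1-dimethyl-2-tetralone ethylene ketal
Product: 6 β,γ-unsaturated ketone (C8 ketone; C5=C10 alkene; C3 dioxolane), via dienol ether 5 (not isolated)
Conditions: Li, NH3(l), THF, t-BuOH, −78 to −33 °C; then (CO2H)2, MeOH–H2O, rt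
Reagents that add atoms: water, O
Why: Birch reduction protonates the anisole ring at the unsubstituted positions ortho and meta to OMe (C9 and C6), leaving the enol ether and the tetrasubstituted ring-fusion alkene of 5, and oxalic acid then hydrolyses only the enol ether without cleaving the dioxolane or moving the C5=C10 bond.

Step 4
Reactants: 6 β,γ-unsaturated ketone
Product: 7 (4aS)-6,6-ethylenedioxy-5,5-dimethyl-4,4a,5,6,7,8-hexahydronaphthalen-2(3H)-one (C8 ketone; C9=C10 alkene; H-5 β)
Conditions: 9-amino-9-deoxy-epi-quinine or 9-amino-9-deoxy-epi-quinidine (10 mol %, pseudo-enantiomer that gives the 4aS enone), 4-nitrobenzoic acid (20 mol %), toluene, −20 °C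
Reagents that add atoms: none
Why: Catalytic enantioselective β,γ to α,β enone isomerisation by cooperative iminium–base catalysis, in which the primary amine gives the dienamine after deprotonation at C9 and the protonated quinuclidine returns the proton to one face of C5, the conjugated enone being the thermodynamic sink; C5 is set by the catalyst.

Step 5
Reactants: 8 isofraxidin (7-hydroxy-6,8-dimethoxycoumarin)
Product: 9 7-(chloromethoxy)-6,8-dimethoxycoumarin
Conditions: ClCH2OSO2Cl, Bu4NHSO4 (cat.), K2CO3, CH2Cl2–H2O, 0 °C to rt
Reagents that add atoms: chloromethyl chlorosulfate, ClCOS(=O)(=O)Cl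
Why: Phase-transfer O-alkylation of the phenoxide, in which chlorosulfate is by far the better leaving group so that SN2 displacement gives the aryl chloromethyl ether, while the two-phase system keeps the moisture-sensitive product away from base.

Step 6
Reactants: 7 (4aS)-enone ketal; 9 7-(chloromethoxy)-6,8-dimethoxycoumarin
Product: 11 7-{[(5S,9S,10S)-3,3-ethylenedioxy-8-oxo-12-nor-5β-driman-11-yl]oxy}-6,8-dimethoxycoumarin (cis-decalin; 10-CH3 and H-5 and 9-CH2OAr all β), via lithium enolate 10 (not isolated)
Conditions: Me2CuLi (1.3 equiv, from MeLi and CuI), Et2O, −78 to 0 °C; then 9 (1.5 equiv), THF, −78 to −20 °C; cold aq. NH4Cl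
Reagents that add atoms: lithium dimethylcuprate, [Li+].C[Cu-]C (made in the flask from methyllithium, [Li]C, and CuI)
Why: Lithium dimethylcuprate forms a π-complex with enone 7 and transfers methyl to C10 by oxidative addition–reductive elimination, which leaves lithium enolate 10 with its double bond fixed between C8 and C9; this enolate then displaces chloride from the α-chloro ether 9 in an SN2 step at C11. The closest known reaction type is the tandem conjugate addition–enolate alkylation (vicinal difunctionalisation) of cyclohexenones, with alkoxymethyl chlorides as the trapping halides. No ring is closed. C10 is controlled by C5: the quaternary C4 stands out of the enone plane on the α face next to C10, so methyl enters anti to it on the face of H-5 and the ring fusion becomes cis; C9 is controlled by the new cis-fused bicycle, because ring A with its C4 substituents covers the α face and the electrophile enters on the convex β face, antiperiplanar to the C10–C1 bond and cis to the angular methyl. The step needs C- over O-alkylation (lithium counter-ion in ether/THF and an SN2-type aryloxymethyl chloride favour carbon), alkylation at C9 and not C7 (the enolate is trapped cold before it can equilibrate), and survival of the coumarin and of the β-aryloxy ketone (only a small excess of cuprate, chloride 9 far more electrophilic than the lactone, cold buffered quench against E1cB loss of the aryloxide).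

Step 7
Reactants: 11 β-aryloxy ketone
Product: 12 7-{[(5S,9S,10S)-3,3-ethylenedioxy-5β-drim-8(12)-en-11-yl]oxy}-6,8-dimethoxycoumarin
Conditions: Zn, CH2Br2, TiCl4, THF–CH2Cl2, 0 °C to rt
Reagents that add atoms: dibromomethane, BrCBr
Why: Takai–Lombardo methylenation, in which the non-basic CH2(ZnBr)2/TiCl4 reagent adds to the ketone and collapses with loss of Ti–O, so C9 is not epimerised, the β-aryloxy group is not eliminated, and the lactone and dioxolane do not react.

Step 8
Reactants: 12 methylene ketal
Product: 13 7-{[(5S,9S,10S)-3-oxo-5β-drim-8(12)-en-11-yl]oxy}-6,8-dimethoxycoumarin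
Conditions: 1 M HCl, THF, rt
Reagents that add atoms: water, O
Why: Acid-catalysed hydrolysis of the dioxolane, eased by relief of strain next to the gem-dimethyl carbon, under dilute acid at room temperature that leaves the 1,1-disubstituted alkene, the aryl alkyl ether and the lactone intact.

Step 9
Reactants: 13 C3 ketone
Product: 15 7-{[(2R,5S,9S,10S)-2α-hydroxy-3-oxo-5β-drim-8(12)-en-11-yl]oxy}-6,8-dimethoxycoumarin, via potassium enolate 14 (not isolated)
Conditions: KHMDS, THF, −78 °C; then 2-(phenylsulfonyl)-3-phenyloxaziridine, −78 °C; AcOH quench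
Reagents that add atoms: 2-(phenylsulfonyl)-3-phenyloxaziridine, O=S(=O)(c1ccccc1)N1OC1c1ccccc1
Why: Davis oxidation of a ketone enolate, in which C2 is the only enolisable position of the C3 ketone and the oxaziridine transfers oxygen to the α face of enolate 14, away from the axial 10β- and 4β-methyl groups, to give the equatorial 2α-alcohol (2R), which is also the more stable epimer.

Step 10
Reactants: 15 2α-hydroxy ketone
Product: 16 7-{[(2R,5S,9S,10S)-2α-acetoxy-3-oxo-5β-drim-8(12)-en-11-yl]oxy}-6,8-dimethoxycoumarin (target)
Conditions: Ac2O, pyridine, DMAP (cat.), CH2Cl2, 0 °C to rt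
Reagents that add atoms: acetic anhydride, CC(=O)OC(C)=O
Why: DMAP-catalysed acylation of the secondary α-ketol with retention at C2, under mild conditions that avoid epimerisation or ketol rearrangement.

**Compound list**

1 | 6-methoxy-2-tetralone | COc1ccc2c(c1)CCC(=O)C2 | starting material
2 | 6-methoxy-1-methyl-2-tetralone (racemic) | COc1ccc2c(c1)CCC(=O)C2C | intermediate
3 | 6-methoxy-1,1-dimethyl-2-tetralone | COc1ccc2c(c1)CCC(=O)C2(C)C | intermediate
4 | 6-methoxy-1,1-dimethyl-2-tetralone ethylene ketal | COc1ccc2c(c1)CCC1(OCCO1)C2(C)C | intermediate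
5 | dienol ether from Birch reduction (C7=C8 enol ether with 8-OMe; C5=C10 alkene; C3 dioxolane) | COC1=CCC2=C(C1)CCC1(OCCO1)C2(C)C | intermediate
6 | 6,6-ethylenedioxy-5,5-dimethyl-3,4,5,6,7,8-hexahydronaphthalen-2(1H)-one (C8 ketone; C5=C10 alkene) | O=C1CCC2=C(C1)CCC1(OCCO1)C2(C)C | intermediate
7 | (4aS)-6,6-ethylenedioxy-5,5-dimethyl-4,4a,5,6,7,8-hexahydronaphthalen-2(3H)-one (C8 ketone; C9=C10 alkene; H-5 β) | O=C1C=C2CCC3(OCCO3)C(C)(C)[C@H]2CC1 | intermediate
8 | isofraxidin (7-hydroxy-6,8-dimethoxycoumarin) | COc1cc2ccc(=O)oc2c(OC)c1O | starting material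
9 | 7-(chloromethoxy)-6,8-dimethoxycoumarin | COc1cc2ccc(=O)oc2c(OC)c1OCCl | intermediate
10 | lithium enolate (C8–OLi; C8=C9; cis-fused; 10β-CH3; 5β-H; C3 dioxolane) | [Li]OC1=C[C@@]2(C)CCC3(OCCO3)C(C)(C)[C@H]2CC1 | intermediate
11 | 7-{[(5S,9S,10S)-3,3-ethylenedioxy-8-oxo-12-nor-5β-driman-11-yl]oxy}-6,8-dimethoxycoumarin | O=C1CC[C@@H]2C(C)(C)C3(OCCO3)CC[C@]2(C)[C@H]1COc1c(OC)cc2ccc(=O)oc2c1OC | intermediate
12 | 7-{[(5S,9S,10S)-3,3-ethylenedioxy-5β-drim-8(12)-en-11-yl]oxy}-6,8-dimethoxycoumarin | C=C1CC[C@@H]2C(C)(C)C3(OCCO3)CC[C@]2(C)[C@H]1COc1c(OC)cc2ccc(=O)oc2c1OC | intermediate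
13 | 7-{[(5S,9S,10S)-3-oxo-5β-drim-8(12)-en-11-yl]oxy}-6,8-dimethoxycoumarin | C=C1CC[C@@H]2C(C)(C)C(=O)CC[C@]2(C)[C@H]1COc1c(OC)cc2ccc(=O)oc2c1OC | intermediate
14 | potassium Δ2-enolate of 13 (C3–OK; C2=C3) | C=C1CC[C@@H]2C(C)(C)C(O[K])=CC[C@]2(C)[C@H]1COc1c(OC)cc2ccc(=O)oc2c1OC | intermediate
15 | 7-{[(2R,5S,9S,10S)-2α-hydroxy-3-oxo-5β-drim-8(12)-en-11-yl]oxy}-6,8-dimethoxycoumarin | C=C1CC[C@@H]2C(C)(C)C(=O)[C@H](O)C[C@]2(C)[C@H]1COc1c(OC)cc2ccc(=O)oc2c1OC | intermediate
16 | 7-{[(2R,5S,9S,10S)-2α-acetoxy-3-oxo-5β-drim-8(12)-en-11-yl]oxy}-6,8-dimethoxycoumarin | C=C1CC[C@@H]2C(C)(C)C(=O)[C@H](OC(C)=O)C[C@]2(C)[C@H]1COc1c(OC)cc2ccc(=O)oc2c1OC | target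

**Step count**

Total: 10 steps. Longest linear sequence: 9 steps (steps 1–4 and 6–10, from 6-methoxy-2-tetralone).

**Steps most likely to fail**

Step 6 (key step). The enolate may be alkylated on oxygen, may exchange protons before it is trapped, may take the electrophile on the wrong face of C9, or the cuprate/enolate may attack the coumarin. The fallback sets out from 7 and comes back to the route at 12. The same cuprate addition is quenched with N-phenyl-bis(trifluoromethanesulfonimide) to give the C8 enol triflate F1. Kumada coupling with Me3SiCH2MgCl under the zerovalent palladium complex Pd(PPh3)4 in THF gives the allylsilane F2. A Hosomi–Sakurai SE2′ alkylation of F2 with 9 (AgOTf, 2,6-di-tert-butylpyridine, CH2Cl2, −78 °C) should then form the same C9–C11 bond on the convex β face while the double bond moves to C8=C12. This gives 12 directly and avoids the β-aryloxy ketone and step 7.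

Step 4. Proton return to C5, next to the quaternary C4, may be slow or poorly face-selective, so the enone may form with low enantiomeric purity. The fallback sets out from 6 and comes back at 7. NaOMe in MeOH isomerises 6 to the racemic enone F3. Lithiated (S)-N,S-dimethyl-S-phenylsulfoximine (THF, −78 °C) adds to its ketone, and the diastereomeric adducts are separated by chromatography; the one derived from the 4aS enone is the β-hydroxysulfoximine F4. Thermolysis of F4 in refluxing toluene releases 7 and the sulfoximine.

Step 7. The ketone may enolise toward C9 with E1cB loss of the aryloxide or epimerisation, or the hindered carbonyl may be methylenated only slowly. The fallback sets out from 11 and comes back at 13. The non-basic organocerium reagent from Me3SiCH2Li and CeCl3 (THF, −78 °C) should add to the ketone faster than to the lactone and give the β-hydroxysilane F5. Treatment with 1 M HCl in THF then effects Peterson elimination to the exocyclic methylene and hydrolysis of the dioxolane in the same flask, arriving at 13.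

Further compounds
F1 | step 6 | C8 enol triflate of the cis-fused 10β-methyl decalone ketal (C8=C9) | O=S(=O)(OC1=C[C@@]2(C)CCC3(OCCO3)C(C)(C)[C@H]2CC1)C(F)(F)F
F2 | step 6 | allylsilane, C8-(trimethylsilylmethyl) with C8=C9 alkene | C[Si](C)(C)CC1=C[C@@]2(C)CCC3(OCCO3)C(C)(C)[C@H]2CC1
F3 | step 4 | racemic 6,6-ethylenedioxy-5,5-dimethyl-4,4a,5,6,7,8-hexahydronaphthalen-2(3H)-one | O=C1C=C2CCC3(OCCO3)C(C)(C)C2CC1
F4 | step 4 | β-hydroxysulfoximine from the 4aS enone and (S)-N,S-dimethyl-S-phenylsulfoximine (C8 carbinol configuration not assigned) | CN=[S@@](CC1(O)C=C2CCC3(OCCO3)C(C)(C)[C@H]2CC1)(=O)c1ccccc1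
F5 | step 7 | β-hydroxysilane from 11, C8 tertiary alcohol bearing CH2SiMe3 (C8 configuration not assigned) | C[Si](C)(C)CC1(O)CC[C@@H]2C(C)(C)C3(OCCO3)CC[C@]2(C)[C@H]1COc1c(OC)cc2ccc(=O)oc2c1OC
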